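## Structural features

The target is one cyclohexane (C5–C10) in which every ring carbon is a stereocentre, and a seventh centre, C1, sits on the oxirane attached to the quaternary C10. A trans-fused α-methylene-γ-butyrolactone spans C7 (through C11) and C8 (through oxygen). C6 carries a methacrylate, C9 a free hydroxyl, C10 the methyl C14 and the C1–C2 oxirane, and C5 a 2-substituted acrolein (C4, C3, C15). C4, O6, C11 and C14 lie on one face of the ring, and O8, O9 and C1 on the other. The trans-lactone therefore locks the chair with C4, C11, O8 and C1 equatorial and O6, O9 and C14 axial, O6 being syn-axial to C14. The fragile groups are three Michael acceptors (enal, methylene lactone, methacrylate), a terminal epoxide, and an ester, a lactone and a free alcohol on neighbouring carbons that can exchange acyl groups. The real difficulties are the quaternary C10 between C5 and C9, telling O6, O8 and O9 apart, and C1, which sits on a freely rotating two-carbon arm. The key step uses the cis relation between O6 and the C7–C11 bond: a two-atom tether on O6 (C12–C11) can reach C7 of a C9 enone only on the face of O6. The price is that C12 must later be handed from O6 to O8.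

## Logic of the disconnections

**38 ⇒ 37.** The two C–O bonds of the oxirane are cut last because the epoxide is the most fragile group. In 37 the only hydroxyl (O9–H) is homoallylic to the only electron-rich alkene, so chemoselectivity is built in. The forward step must choose one face of a rotating vinyl group.

**37 ⇒ 35.** The C15–O bond is cut back to a C–H bond. An isopropenyl group is a robust stand-in for the acrolein through all earlier basic, reducing and radical steps. The forward oxidation must pick the one allylic methyl on an electron-rich alkene and leave the secondary C9 alcohol alone.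

**35 ⇒ 33.** The C11=C13 double bond is traced to a dimethylaminomethyl group. This keeps a Michael acceptor out of the acylation and lactonisation steps. The forward step is a quaternisation and elimination that the methacrylate and the free alcohol must tolerate.

**33 ⇒ 31.** The O8–C12 lactone bond and the free O8–H and O9–H are traced to an amide and one isopropylidene acetal. With O6 already esterified and O9 unable to reach C12, only O8 can close, so no separate protection of O9 is needed. The forward step needs acid that spares the isopropenyl group.

**31 ⇒ 29 ⇒ 27.** The methacrylate C–O bond and then the amide C–N bond are cut, which leads back to a cis-fused lactone on O6. A cis-fused lactone on O6 is expected to be preferred thermodynamically over the trans-fused one on O8, so a simple equilibration cannot be trusted. The O6–C12 bond is therefore broken irreversibly by aminolysis, and O6 is capped with its final ester before C12 is offered to O8. The forward acylation must work on an axial, hindered alcohol.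

**27 ⇒ 24.** The C11–C13 bond is cut to a lactone enolate and an iminium salt. At this stage the lactone α-position is the only acidic C–H.

**24 ⇒ 23 ⇒ 21 ⇒ 20 ⇒ 18.** These cuts return C12 to the acetal level, remove the acetal protection, return C9 to a ketone and remove O8. The C9 ketone left by the key step has only one enolisable side, so O8 enters regiospecifically, and the ketone then accepts hydride to give O9. The forward steps demand delivery of oxygen to C8 on the vinyl face and of hydride to C9 from the methyl face.

**18 ⇒ 17 (key).** The C7–C11 bond is cut, which opens the five-membered acetal ring. This removes one ring and one stereocentre and leaves a monocyclic 4-oxy-cyclohexenone. The forward radical closure must beat reduction and must prefer the enone over the other alkenes.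

**17 ⇒ 14 + 15 + 16.** The acetal C–O and the C–Br bonds are cut to an allylic alcohol, an enol ether and a bromine source. The demand is that the enol ether is the most nucleophilic alkene present.

**14 ⇒ 13 ⇒ 11 ⇒ 8.** The C6–O bond is traced through an inversion to the epimeric alcohol and then to a C6–H bond of an enone. Oxygen is expected to enter anti to the adjacent isopropenyl group, so one inversion is planned. The forward oxidation must attack the γ-terminus of a dienol ether and not C8.

**8 ⇒ 6.** The C7=C8 double bond is removed. The saturated ketone can be enolised only towards C8, so the forward dehydrogenation is regiospecific.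

**6 ⇒ 5 ⇒ 1 + 2 + 3.** The C1=C2 double bond is traced to an aldol carbinol, and the C10–C1 and C5–C4 bonds are cut to an enone, an alkenyl Grignard reagent and an aldehyde. This reduces three carbon–carbon connections and two stereocentres to one catalytic conjugate addition with enolate trapping. The forward step must control the absolute configuration at C5; the trans relation at C10 follows from the cyclic enolate.

## Other disconnections considered

**Alternative 1:** The cut is through C9–C10 and C1–O. In the forward direction NaOCl turns the aldoxime of the open-chain lactone A1 into a nitrile oxide, which adds across the (Z)-C10–C1 alkene to give the isoxazoline-fused cyclohexane A2.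
- In its favour: the ring, the quaternary C10 and the oxygen-bearing C1 arise in one suprafacial event, so the C1/C10 relation follows from alkene geometry. On this point it is better than the chosen plan, where C1 is the least secure centre. A2 also already holds the trans-lactone on O8 and a protected O6, so no acyl relay is needed, which is also better.
- Against it: A1 must carry four contiguous stereocentres (C5–C8) on an open chain together with a geometrically pure trisubstituted alkene. The facial sense of the cycloaddition relative to C5 rests on chain conformation only. After N–O cleavage C9 is again a ketone and needs the same axial-selective reduction as in the chosen plan, so the two are equal there.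
- Further steps: C1–OH and C2–OBn must still become the oxirane, the ketal must become isopropenyl and then the enal, and methylenation and esterification remain.
- Comparison: a concerted cycloaddition and a radical chain are comparably mild, but the step count would be clearly higher.

**Alternative 2:** The cut is C6–C7. A chiral triazolium salt with KN(SiMe3)2 converts the aldehyde of the enoate A3 into an acyl anion equivalent, which adds to the enoate β-carbon and gives the cyclohexanone A4.
- In its favour: the C6 ketone lets C5 and C7 equilibrate to their equatorial arrangement, and O6 comes from a late hydride addition. O8 and O9 arrive as one acetal, separate from O6, so lactonisation onto O8 is unambiguous. That is equal to the amide relay of the chosen plan and needs fewer operations. The step is catalytic and metal-free.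
- Against it: the aldehyde of A3 is α-branched and next to a quaternary carbon, a poor donor for this umpolung. The γ-alkoxy enoate can eliminate under the basic conditions. C7 would depend on the catalyst overriding substrate bias, whereas the tether of the chosen plan fixes C7 with certainty. The C6 ketone must then be reduced to the axial alcohol, cis to both neighbours.
- Comparison: A3 needs the quaternary C10 built on an open chain beside two oxygenated centres, so step economy is no better.

**Alternative 3:** The cut is C5–C10. Pd2(dba)3 with a chiral diphosphine ionises the allylic carbonate A5, and the β-keto ester enolate attacks the inner allyl terminus to give the cyclohexanone A6.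
- In its favour: the hardest bond, to the quaternary carbon, is formed catalytically, and alkene geometry and the C10 epimers converge through allyl equilibration. The lactone and the C9 carbonyl are already in place, so no tether has to change oxidation level or migrate, which is better than the chosen plan. C5 is set as securely as by the conjugate addition, so the two are equal there.
- Against it: the two faces of the enolate (methyl against ester) differ little, so the C10 configuration is the weak point. The chosen plan sets C10 by anti alkylation of a cyclic enolate. The C10 ester must be turned into a vinyl group in three further steps beside a lactone and a ketone. C8, between the ketone and the lactone oxygen, can epimerise under base. A5 again requires three contiguous centres on an open chain.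
- Comparison: an ionic, catalyst-controlled closure replaces a substrate-controlled radical one, at a longer overall sequence.

Key step: step 8

Remark on naming: elemane numbering is used for all ring compounds. "Methyl face" is the ring face that carries C14; "vinyl face" is the opposite one. From 18 onwards C4, O6 and C11 are on the methyl face and C1, O8 and O9 on the vinyl face unless stated.

Assumption: in steps 1 and 19 the antipode of the chiral ligand that gives the stated configuration is used; if the other antipode is needed in step 19, it is exchanged without other change.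

## Route

Step 1
Reactants: 1 2-methylcyclohex-2-en-1-one; 2 isopropenylmagnesium bromide; 3 acetaldehyde
Product: 5 (2R,3S)-2-(1-hydroxyethyl)-2-methyl-3-(prop-1-en-2-yl)cyclohexan-1-one as carbinol epimers, via magnesium enolate 4 (not isolated)
Conditions: CuBr·SMe2 (5 mol %), 1-[2-(diphenylphosphino)ferrocenyl]ethyldicyclohexylphosphine (Josiphos, 6 mol %, enantiomer chosen for the configuration of 4), t-BuOMe, −78 °C; then MeCHO, −78 °C; aq. NH4Cl
Reagents that add atoms: isopropenylmagnesium bromide 2, CC(=C)[Mg]Br; acetaldehyde 3, CC=O
Why: Copper-catalysed asymmetric conjugate addition sets C5 under ligand control, and the regiodefined enolate 4 undergoes aldol addition anti to the pseudo-axial C5 substituent, which fixes the quaternary C10 with its two-carbon arm trans to isopropenyl. The carbinol centre is left uncontrolled because step 2 removes it.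

Step 2
Reactants: 5 (2R,3S)-2-(1-hydroxyethyl)-2-methyl-3-(prop-1-en-2-yl)cyclohexan-1-one
Product: 6 (2S,3S)-2-ethenyl-2-methyl-3-(prop-1-en-2-yl)cyclohexan-1-one
Conditions: methyl N-(triethylammoniosulfonyl)carbamate (Burgess reagent), benzene, 60 °C
Reagents that add atoms: none
Why: Burgess dehydration is a syn elimination through the sulfamate ester; the only β-hydrogens are on the methyl group because the other neighbour is quaternary, so the vinyl group is the sole possible alkene.

Step 3
Reactants: 6 (2S,3S)-2-ethenyl-2-methyl-3-(prop-1-en-2-yl)cyclohexan-1-one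
Product: 8 (5S,6S)-6-ethenyl-6-methyl-5-(prop-1-en-2-yl)cyclohex-2-en-1-one, via silyl enol ether 7 (not isolated)
Conditions: Me3SiOTf, Et3N, CH2Cl2, 0 °C; then Pd(OAc)2 (1.05 equiv), MeCN, rt
Reagents that add atoms: none
Why: Saegusa–Ito dehydrogenation; only C8 can be enolised because C10 is quaternary, and divalent palladium then gives the C7–C8 enone by β-hydride elimination.

Step 4
Reactants: 8 (5S,6S)-6-ethenyl-6-methyl-5-(prop-1-en-2-yl)cyclohex-2-en-1-one
Product: 11 (4S,5S,6S)-6-ethenyl-4-hydroxy-6-methyl-5-(prop-1-en-2-yl)cyclohex-2-en-1-one, via silyl dienol ether 9 (not isolated), via epoxy silyl enol ether 10 (not isolated)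
Conditions: Me3SiOTf, Et3N, CH2Cl2, 0 °C; then 3-chloroperbenzoic acid (1.05 equiv), NaHCO3, CH2Cl2, −40 °C; dilute HCl work-up
Reagents that add atoms: 3-chloroperbenzoic acid, OOC(=O)c1cccc(Cl)c1
Why: Vinylogous Rubottom oxidation; the only possible dienol ether 9 is epoxidised at its C6–C7 terminus, expected anti to the adjacent pseudo-axial isopropenyl group, and 10 opens to the γ-hydroxy enone. Any C6 epimer formed is already 14 and joins at step 7.

Step 5
Reactants: 11 (4S,5S,6S)-6-ethenyl-4-hydroxy-6-methyl-5-(prop-1-en-2-yl)cyclohex-2-en-1-one; 12 4-nitrobenzoic acid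
Product: 13 (1R,5S,6S)-5-ethenyl-5-methyl-4-oxo-6-(prop-1-en-2-yl)cyclohex-2-en-1-yl 4-nitrobenzoate
Conditions: PPh3, diisopropyl azodicarboxylate, THF, 0 °C → rt
Reagents that add atoms: 4-nitrobenzoic acid 12, OC(=O)c1ccc(cc1)[N+](=O)[O-]
Why: Mitsunobu esterification inverts C6 by SN2 displacement of the oxyphosphonium group and places the oxygen cis to isopropenyl. Elimination is disfavoured because H5 is syn to the leaving group.

Step 6
Reactants: 13 (1R,5S,6S)-5-ethenyl-5-methyl-4-oxo-6-(prop-1-en-2-yl)cyclohex-2-en-1-yl 4-nitrobenzoate
Product: 14 (4R,5S,6S)-6-ethenyl-4-hydroxy-6-methyl-5-(prop-1-en-2-yl)cyclohex-2-en-1-one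
Conditions: K2CO3 (0.2 equiv), MeOH, 0 °C, short contact
Reagents that add atoms: none
Why: Transesterification cleaves the activated ester at the acyl carbon, so the new C6 configuration is untouched; low temperature and short contact limit base isomerisation of the γ-hydroxy enone.

Step 7
Reactants: 14 (4R,5S,6S)-6-ethenyl-4-hydroxy-6-methyl-5-(prop-1-en-2-yl)cyclohex-2-en-1-one; 15 ethyl vinyl ether; 16 N-bromosuccinimide
Product: 17 (4R,5S,6S)-4-(2-bromo-1-ethoxyethoxy)-6-ethenyl-6-methyl-5-(prop-1-en-2-yl)cyclohex-2-en-1-one (acetal epimers)
Conditions: ethyl vinyl ether (5 equiv), N-bromosuccinimide (1.2 equiv), CH2Cl2, −20 → 0 °C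
Reagents that add atoms: ethyl vinyl ether 15, CCOC=C; N-bromosuccinimide 16, O=C1CCC(=O)N1Br
Why: Bromoacetalisation; the bromonium or oxocarbenium ion from the enol ether is captured by O6–H. The enol ether is far more nucleophilic than the vinyl, isopropenyl or enone alkenes.

Step 8
Reactants: 17 (4R,5S,6S)-4-(2-bromo-1-ethoxyethoxy)-6-ethenyl-6-methyl-5-(prop-1-en-2-yl)cyclohex-2-en-1-one
Product: 18 cis-fused ethoxy acetal ketone (12-ethoxy-6,12-epoxyelema-1,3-dien-9-one; O6 and C11 on the methyl face; C12 epimers)
Conditions: Bu3SnH (1.3 equiv, slow addition), azobisisobutyronitrile (0.2 equiv), benzene (0.01 M), 80 °C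
Reagents that add atoms: none
Why: Bu3Sn• abstracts bromine from 17 to give the primary, nucleophilic C11 radical, which adds 5-exo-trig to C7, the β-carbon of the electron-poor C9 enone, forming C7–C11 and the tetrahydrofuran acetal ring; the resulting C8 radical next to the ketone takes hydrogen from Bu3SnH and carries the chain. The closest known reaction type is the Ueno–Stork haloacetal cyclisation onto cyclohexenones. The one ring closed is five-membered and its closure is exo, and because the tether from O6 to C11 is only two atoms long it can reach C7 solely on the face of O6, so the ring fusion is necessarily cis. C7 is therefore the only new controlled stereocentre and is dictated by C6 (C11 on the methyl face); C8 becomes a methylene and C12 stays an epimer mixture that step 12 erases. The step needs chemoselectivity for the enone over the vinyl and isopropenyl groups, which polarity matching secures, since closure onto isopropenyl would be a slower 6-exo or 7-endo addition to an unactivated alkene. It also needs closure to outrun direct reduction, which slow addition of the stannane at high dilution secures.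

Step 9
Reactants: 18 cis-fused ethoxy acetal ketone
Product: 20 8-hydroxy ketone (8-OH on the vinyl face; acetal unchanged), via potassium enolate 19 (not isolated)
Conditions: KN(SiMe3)2 (1.1 equiv), THF, −78 °C; then 3-phenyl-2-(phenylsulfonyl)oxaziridine, −78 °C; aq. NH4Cl
Reagents that add atoms: 3-phenyl-2-(phenylsulfonyl)oxaziridine, O=S(=O)(c1ccccc1)N1OC1c1ccccc1
Why: Davis enolate hydroxylation; only the C8–C9 enolate can form, and the oxidant approaches C8 on the vinyl face because the methyl face is screened by the syn-axial O6 and C14. This gives the equatorial 8-OH trans to C11.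

Step 10
Reactants: 20 8-hydroxy ketone
Product: 21 cis-8,9-diol (both hydroxyls on the vinyl face; 9-OH axial)
Conditions: LiBH(s-Bu)3 (2.5 equiv), THF, −78 °C; then NaOH, H2O2, 0 °C
Reagents that add atoms: none
Why: A bulky trialkylborohydride attacks a cyclohexanone flanked by a quaternary carbon along the equatorial trajectory, here from the methyl face, which gives the axial C9 alcohol cis to O8. This is the same sense as the known reduction of 4,4-dimethyl-3-keto steroids to axial alcohols with this reagent class.

Step 11
Reactants: 21 cis-8,9-diol; 22 2,2-diethoxypropane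
Product: 23 8,9-O-isopropylidene acetal of 21
Conditions: 2,2-diethoxypropane, pyridinium 4-toluenesulfonate (cat.), CH2Cl2, rt
Reagents that add atoms: 2,2-diethoxypropane 22, CCOC(C)(C)OCC
Why: Acetalisation of an axial–equatorial cis-diol to a five-membered ketal; the reagent releases only ethanol, so the ethoxy acetal at C12 is not scrambled.

Step 12
Reactants: 23 8,9-O-isopropylidene acetal
Product: 24 cis-fused 6,12-lactone (8,9-isopropylidenedioxyelema-1,3-dien-12,6-olide)
Conditions: CrO3, H2SO4, acetone–H2O, 0 °C
Reagents that add atoms: water, O
Why: Jones oxidation; acid hydrolysis of the ethoxy acetal to the lactol is followed by chromic acid oxidation to the γ-lactone. Acetone as solvent keeps the isopropylidene acetal in place, and no free alcohol remains to be over-oxidised.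

Step 13
Reactants: 24 cis-fused 6,12-lactone; 25 N,N-dimethylmethyleneiminium iodide
Product: 27 11-(dimethylaminomethyl) lactone (C11 epimers), via lithium enolate 26 (not isolated)
Conditions: LiN(i-Pr)2 (1.2 equiv), THF, −78 °C; then N,N-dimethylmethyleneiminium iodide, −78 → 0 °C
Reagents that add atoms: N,N-dimethylmethyleneiminium iodide 25, C[N+](C)=C.[I-]
Why: Mannich reaction of the lactone enolate, the only acidic C–H left, installs C13 as an aminomethyl group, a masked exocyclic methylene that is inert to the later amine, acylation and acid steps. The C11 configuration is irrelevant because C11 becomes trigonal in step 17.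

Step 14
Reactants: 27 11-(dimethylaminomethyl) lactone; 28 dimethylamine hydrochloride
Product: 29 6-hydroxy N,N-dimethylamide (ring-opened at O6–C12)
Conditions: Me2NH·HCl (4 equiv), AlMe3 (4 equiv), CH2Cl2, 0 → 40 °C; aq. potassium sodium tartrate
Reagents that add atoms: dimethylamine hydrochloride 28, CNC.Cl
Why: Aminolysis of the lactone by the aluminium amide opens the O6–C12 bond and frees O6–H. The amide does not re-close under the basic conditions of the next step, so the preferred cis-lactone cannot re-form.

Step 15
Reactants: 29 6-hydroxy N,N-dimethylamide; 30 methacrylic anhydride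
Product: 31 6-O-methacryloyl amide
Conditions: methacrylic anhydride (3 equiv), 4-(dimethylamino)pyridine (1 equiv), Et3N, CH2Cl2, rt → 40 °C
Reagents that add atoms: methacrylic anhydride 30, CC(=C)C(=O)OC(=O)C(C)=C
Why: Nucleophile-catalysed acylation of the only free hydroxyl installs the final C6 ester while O8 and O9 are masked together; the acylpyridinium intermediate is reactive enough for the axial alcohol.

Step 16
Reactants: 31 6-O-methacryloyl amide
Product: 33 trans-fused 8,12-lactone with free axial 9-OH and the 11-(dimethylaminomethyl) group, via diol amide 32 (not isolated)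
Conditions: AcOH–H2O (4:1), 70 °C
Reagents that add atoms: none
Why: Acid hydrolysis of the ketal frees O8–H and O9–H, and the equatorial O8–H then closes the γ-lactone by acid-promoted acyl transfer from the amide. The regiochemistry is fixed by constitution, because O6 is esterified and O9 is trans-1,3 to the side chain and cannot reach C12, so O9 is released without a protecting group of its own.

Step 17
Reactants: 33 trans-fused 8,12-lactone
Product: 35 α-methylene lactone (9-hydroxy-6-methacryloyloxyelema-1,3,11(13)-trien-12,8-olide), via ammonium iodide 34 (not isolated)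
Conditions: MeI (excess), MeCN, rt; then aq. NaHCO3, EtOAc, rt
Reagents that add atoms: none
Why: Quaternisation of the Mannich base followed by E1cB loss of trimethylamine unveils the exocyclic methylene under conditions too mild to move the esters.

Step 18
Reactants: 35 α-methylene lactone
Product: 37 enal (15-oxo derivative of 35), via allylic alcohol 36 (not isolated)
Conditions: SeO2 (0.5 equiv), t-BuOOH, CH2Cl2, rt; then MnO2, CH2Cl2, rt
Reagents that add atoms: selenium dioxide, O=[Se]=O (oxygen carrier, reoxidised by tert-butyl hydroperoxide, CC(C)(C)OO)
Why: Allylic oxidation by an ene reaction and [2,3]-shift; the isopropenyl group is the only electron-rich alkene with allylic hydrogens (the vinyl has none, and the methacrylate and methylene lactone are deactivated), and its methyl reacts in preference to the hindered C5–H. MnO2 then oxidises only the allylic alcohol and leaves the C9 hydroxyl.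

Step 19
Reactants: 37 enal
Product: 38 target, (1R,5R,6S,7S,8R,9S,10S)-1,2-epoxy-9-hydroxy-6-methacryloyloxy-15-oxoelema-3,11(13)-dien-12,8-olide
Conditions: VO(Oi-Pr)3 (5 mol %), (R,R)-N,N′-dihydroxy-N,N′-bis(diphenylacetyl)cyclohexane-1,2-diamine (6 mol %), cumene hydroperoxide, toluene, 0 °C → rt
Reagents that add atoms: cumene hydroperoxide, CC(C)(OO)c1ccccc1
Why: Hydroxyl-directed epoxidation of a homoallylic alcohol; the vanadium alkoxide at the axial O9 can reach only the vinyl group, and the other alkenes are electron-poor. C1 is set by delivery of oxygen to the Si face of C1 (giving 1R), the face turned towards O9 when the terminal CH2 points away from the axial C14; the chiral bishydroxamic acid ligand is chosen to reinforce that face.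

## Compound list

1 | 2-methylcyclohex-2-en-1-one | CC1=CCCCC1=O | starting material
2 | isopropenylmagnesium bromide | CC(=C)[Mg]Br | starting material
3 | acetaldehyde | CC=O | starting material
4 | bromomagnesium (3S)-2-methyl-3-(prop-1-en-2-yl)cyclohex-1-en-1-olate | C1CCC(O[Mg]Br)=C(C)[C@@H]1C(C)=C | intermediate
5 | (2R,3S)-2-(1-hydroxyethyl)-2-methyl-3-(prop-1-en-2-yl)cyclohexan-1-one, carbinol epimers | C1CCC(=O)[C@@](C)(C(C)O)[C@@H]1C(C)=C | intermediate
6 | (2S,3S)-2-ethenyl-2-methyl-3-(prop-1-en-2-yl)cyclohexan-1-one | C1CCC(=O)[C@@](C)(C=C)[C@@H]1C(C)=C | intermediate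
7 | trimethylsilyl enol ether of 6 (C8=C9) | C1CC=C(O[Si](C)(C)C)[C@@](C)(C=C)[C@@H]1C(C)=C | intermediate
8 | (5S,6S)-6-ethenyl-6-methyl-5-(prop-1-en-2-yl)cyclohex-2-en-1-one | C1C=CC(=O)[C@@](C)(C=C)[C@@H]1C(C)=C | intermediate
9 | trimethylsilyl dienol ether of 8 (C6=C7, C8=C9) | C1=CC=C(O[Si](C)(C)C)[C@@](C)(C=C)[C@@H]1C(C)=C | intermediate
10 | C6–C7 epoxide of 9, oxygen on the vinyl face | C[Si](C)(C)OC1=C[C@@H]2O[C@@H]2[C@@H](C(C)=C)[C@]1(C)C=C | intermediate
11 | (4S,5S,6S)-6-ethenyl-4-hydroxy-6-methyl-5-(prop-1-en-2-yl)cyclohex-2-en-1-one (OH trans to isopropenyl) | O[C@H]1C=CC(=O)[C@@](C)(C=C)[C@@H]1C(C)=C | intermediate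
12 | 4-nitrobenzoic acid | OC(=O)c1ccc(cc1)[N+](=O)[O-] | starting material
13 | (1R,5S,6S)-5-ethenyl-5-methyl-4-oxo-6-(prop-1-en-2-yl)cyclohex-2-en-1-yl 4-nitrobenzoate | O=C(O[C@@H]1C=CC(=O)[C@@](C)(C=C)[C@@H]1C(C)=C)c2ccc(cc2)[N+](=O)[O-] | intermediate
14 | (4R,5S,6S)-6-ethenyl-4-hydroxy-6-methyl-5-(prop-1-en-2-yl)cyclohex-2-en-1-one (OH cis to isopropenyl) | O[C@@H]1C=CC(=O)[C@@](C)(C=C)[C@@H]1C(C)=C | intermediate
15 | ethyl vinyl ether | CCOC=C | starting material
16 | N-bromosuccinimide | O=C1CCC(=O)N1Br | starting material
17 | (4R,5S,6S)-4-(2-bromo-1-ethoxyethoxy)-6-ethenyl-6-methyl-5-(prop-1-en-2-yl)cyclohex-2-en-1-one, acetal epimers | CCOC(CBr)O[C@@H]1C=CC(=O)[C@@](C)(C=C)[C@@H]1C(C)=C | intermediate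
18 | cis-fused ethoxy acetal ketone, 12-ethoxy-6,12-epoxyelema-1,3-dien-9-one, C12 epimers | CCOC1O[C@@H]2[C@H](C1)CC(=O)[C@@](C)(C=C)[C@@H]2C(C)=C | intermediate
19 | potassium C8–C9 enolate of 18 | CCOC1O[C@@H]2[C@H](C1)C=C([O-])[C@@](C)(C=C)[C@@H]2C(C)=C.[K+] | intermediate
20 | 8-hydroxy derivative of 18, 8-OH on the vinyl face | CCOC1O[C@@H]2[C@H](C1)[C@@H](O)C(=O)[C@@](C)(C=C)[C@@H]2C(C)=C | intermediate
21 | cis-8,9-diol, both hydroxyls on the vinyl face, C9 ketone reduced | CCOC1O[C@@H]2[C@H](C1)[C@@H](O)[C@@H](O)[C@@](C)(C=C)[C@@H]2C(C)=C | intermediate
22 | 2,2-diethoxypropane | CCOC(C)(C)OCC | starting material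
23 | 8,9-O-isopropylidene acetal of 21 | CCOC1O[C@@H]2[C@H](C1)[C@H]3OC(C)(C)O[C@H]3[C@@](C)(C=C)[C@@H]2C(C)=C | intermediate
24 | 8,9-isopropylidenedioxyelema-1,3-dien-12,6-olide (cis-fused lactone on O6) | O=C1O[C@@H]2[C@H](C1)[C@H]3OC(C)(C)O[C@H]3[C@@](C)(C=C)[C@@H]2C(C)=C | intermediate
25 | N,N-dimethylmethyleneiminium iodide | C[N+](C)=C.[I-] | starting material
26 | lithium enolate of 24 | [Li+].[O-]C1O[C@@H]2[C@H](C=1)[C@H]3OC(C)(C)O[C@H]3[C@@](C)(C=C)[C@@H]2C(C)=C | intermediate
27 | 11-(dimethylaminomethyl) derivative of 24, C11 epimers | O=C1O[C@@H]2[C@H](C1CN(C)C)[C@H]3OC(C)(C)O[C@H]3[C@@](C)(C=C)[C@@H]2C(C)=C | intermediate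
28 | dimethylamine hydrochloride | CNC.Cl | starting material
29 | 6-hydroxy N,N-dimethylamide (C12 amide, O6–H free, 8,9-ketal, C13 amine) | O[C@@H]1[C@H](C(CN(C)C)C(=O)N(C)C)[C@H]2OC(C)(C)O[C@H]2[C@@](C)(C=C)[C@@H]1C(C)=C | intermediate
30 | methacrylic anhydride | CC(=C)C(=O)OC(=O)C(C)=C | starting material
31 | 6-O-methacryloyl derivative of 29 | C=C(C)C(=O)O[C@@H]1[C@H](C(CN(C)C)C(=O)N(C)C)[C@H]2OC(C)(C)O[C@H]2[C@@](C)(C=C)[C@@H]1C(C)=C | intermediate
32 | 8,9-diol amide (ketal removed from 31) | C=C(C)C(=O)O[C@@H]1[C@H](C(CN(C)C)C(=O)N(C)C)[C@@H](O)[C@@H](O)[C@@](C)(C=C)[C@@H]1C(C)=C | intermediate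
33 | 13-(dimethylamino)-9-hydroxy-6-methacryloyloxyelema-1,3-dien-12,8-olide (trans-fused lactone on O8), C11 epimers | C=C(C)C(=O)O[C@@H]1[C@@H]2C(CN(C)C)C(=O)O[C@H]2[C@@H](O)[C@@](C)(C=C)[C@@H]1C(C)=C | intermediate
34 | trimethylammonium iodide of 33 | C=C(C)C(=O)O[C@@H]1[C@@H]2C(C[N+](C)(C)C)C(=O)O[C@H]2[C@@H](O)[C@@](C)(C=C)[C@@H]1C(C)=C.[I-] | intermediate
35 | 9-hydroxy-6-methacryloyloxyelema-1,3,11(13)-trien-12,8-olide | C=C(C)C(=O)O[C@@H]1[C@@H]2C(=C)C(=O)O[C@H]2[C@@H](O)[C@@](C)(C=C)[C@@H]1C(C)=C | intermediate
36 | 15-hydroxy derivative of 35 | C=C(C)C(=O)O[C@@H]1[C@@H]2C(=C)C(=O)O[C@H]2[C@@H](O)[C@@](C)(C=C)[C@@H]1C(=C)CO | intermediate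
37 | 15-oxo derivative of 35 (enal) | C=C(C)C(=O)O[C@@H]1[C@@H]2C(=C)C(=O)O[C@H]2[C@@H](O)[C@@](C)(C=C)[C@@H]1C(=C)C=O | intermediate
38 | CNP0228781.2, (1R,5R,6S,7S,8R,9S,10S)-1,2-epoxy-9-hydroxy-6-methacryloyloxy-15-oxoelema-3,11(13)-dien-12,8-olide | C=C(C)C(=O)O[C@@H]1[C@@H]2C(=C)C(=O)O[C@H]2[C@@H](O)[C@@](C)([C@@H]2CO2)[C@@H]1C(=C)C=O | target

## Step count and least certain steps

Total step count: 19. Longest linear sequence: 19 steps (1 to 38); all other components are commercial.

**Step 8 (key step).** The most likely failure is hydrogen transfer to the C11 radical before it closes, because the stannane competes with every cyclisation; stannyl radical addition to the enone is the second risk. The fallback forms the same bond by a polar mechanism and sets out from 14. Acylation with methyl 3-chloro-3-oxopropanoate and pyridine should give the mixed malonate F1. Cs2CO3 in MeCN should close C7–C11 by intramolecular Michael addition, cis-fused for the same tether reason, to the keto lactone ester F2. LiCl in wet DMSO at 130 °C (Krapcho dealkoxycarbonylation) should give the keto lactone F3. Hydroxylation as in step 9 gives the 8-hydroxy keto lactone F4, and reduction as in step 10 gives the diol lactone F5; both are kept cold and quenched with acetic acid so that the alkoxides do not move the lactone. Ketalisation as in step 11 returns to the route at 24.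

**Step 1.** The risk is low enantiofacial discrimination, together with competing 1,2-addition, because an alkenyl Grignard reagent and an α-substituted enone are both demanding for the copper catalyst. The fallback sets out from 1 and separates the two events. Rhodium-catalysed asymmetric 1,4-addition of potassium isopropenyltrifluoroborate ([Rh(OH)(cod)]2, BINAP, dioxane–H2O, 90 °C) should give (3R)-2-methyl-3-(prop-1-en-2-yl)cyclohexan-1-one F6. Me3SiCl, NaI and Et3N in MeCN should give the more substituted silyl enol ether F7. MeLi then releases the lithium enolate F8, which adds to acetaldehyde and returns to the route at 5.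

**Step 4.** The risk is oxygen transfer to the C8 terminus of the dienol ether instead of C6, and weak facial bias, because the isopropenyl group shields one face at C6 and the axial vinyl group the other. The fallback sets out from 8 through 9 and changes the mechanism to a [4+2] addition whose connectivity can only give γ-oxygenation. Singlet oxygen (O2, light, tetraphenylporphyrin, CH2Cl2, −78 °C) should give the bicyclic endoperoxide F9. PPh3 followed by dilute HCl then returns to the route at 11, or directly at 14 if the other face reacts.

**Step 10.** The risk is hydride delivery on the vinyl face (axial attack), helped by the O8 alkoxide holding the boron or lithium, which would give the equatorial C9 alcohol. The fallback sets out from 20 and removes the alkoxide so that only steric control remains. t-BuMe2SiOTf and 2,6-lutidine give the 8-silyl ether F10, KBH(s-Bu)3 should give the 9-alcohol F11, and Bu4NF returns to the route at 21.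

**Step 19.** The risk is poor facial selectivity at C1, because the vinyl group rotates freely. The rotamer with CH2 towards C5 leads to 1R and the one with CH2 towards C14 leads to 1S; both can be reached from O9, and simple models do not clearly favour either. The fallback sets out from 37 and replaces stereoselective synthesis by a catalyst-controlled resolution. VO(acac)2 and t-BuOOH give 38 together with its 1S epimer F12. Hydrolytic kinetic resolution with N,N′-bis(3,5-di-tert-butylsalicylidene)cyclohexane-1,2-diaminocobalt acetate (trivalent cobalt, the antipode that consumes 1S) and 0.5 equivalent of water should convert only F12 into the diol F13, leaving 38 to be isolated.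

## Further compounds

F1 | step 8 | methyl malonate ester of 14 | COC(=O)CC(=O)O[C@@H]1C=CC(=O)[C@@](C)(C=C)[C@@H]1C(C)=C
F2 | step 8 | cis-fused 11-methoxycarbonyl 6,12-lactone with C9 ketone, C11 epimers | COC(=O)C1C(=O)O[C@@H]2[C@H]1CC(=O)[C@@](C)(C=C)[C@@H]2C(C)=C
F3 | step 8 | 9-oxoelema-1,3-dien-12,6-olide | O=C1O[C@@H]2[C@H](C1)CC(=O)[C@@](C)(C=C)[C@@H]2C(C)=C
F4 | step 8 | 8-hydroxy-9-oxoelema-1,3-dien-12,6-olide | O=C1O[C@@H]2[C@H](C1)[C@@H](O)C(=O)[C@@](C)(C=C)[C@@H]2C(C)=C
F5 | step 8 | 8,9-dihydroxyelema-1,3-dien-12,6-olide | O=C1O[C@@H]2[C@H](C1)[C@@H](O)[C@@H](O)[C@@](C)(C=C)[C@@H]2C(C)=C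
F6 | step 1 | (3R)-2-methyl-3-(prop-1-en-2-yl)cyclohexan-1-one, C2 epimers | C1CCC(=O)C(C)[C@@H]1C(C)=C
F7 | step 1 | trimethylsilyl enol ether of F6 (C9=C10) | C1CCC(O[Si](C)(C)C)=C(C)[C@@H]1C(C)=C
F8 | step 1 | lithium (3S)-2-methyl-3-(prop-1-en-2-yl)cyclohex-1-en-1-olate | C1CCC([O-])=C(C)[C@@H]1C(C)=C.[Li+]
F9 | step 4 | C6,C9-endoperoxide of 9, peroxide bridge on the vinyl face | C[Si](C)(C)O[C@]12C=C[C@H](OO1)[C@@H](C(C)=C)[C@]2(C)C=C
F10 | step 10 | 8-O-tert-butyldimethylsilyl ether of 20 | CCOC1O[C@@H]2[C@H](C1)[C@@H](O[Si](C)(C)C(C)(C)C)C(=O)[C@@](C)(C=C)[C@@H]2C(C)=C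
F11 | step 10 | 8-O-tert-butyldimethylsilyl ether of 21 | CCOC1O[C@@H]2[C@H](C1)[C@@H](O[Si](C)(C)C(C)(C)C)[C@@H](O)[C@@](C)(C=C)[C@@H]2C(C)=C
F12 | step 19 | 1S epimer of 38 | C=C(C)C(=O)O[C@@H]1[C@@H]2C(=C)C(=O)O[C@H]2[C@@H](O)[C@@](C)([C@H]2CO2)[C@@H]1C(=C)C=O
F13 | step 19 | (1S)-1,2-diol from hydrolysis of F12 | C=C(C)C(=O)O[C@@H]1[C@@H]2C(=C)C(=O)O[C@H]2[C@@H](O)[C@@](C)([C@H](O)CO)[C@@H]1C(=C)C=O
A1 | alternative 1 | open-chain aldoxime with the (Z)-C10–C1 alkene on the trans-lactone | CC(C)(C)[Si](C)(C)O[C@H]([C@@H]1CC(=O)O[C@H]1C=NO)[C@H](/C(C)=C\COCc2ccccc2)C3(C)OCCO3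
A2 | alternative 1 | isoxazoline-fused cyclohexane on the trans-lactone | CC(C)(C)[Si](C)(C)O[C@@H]1[C@@H]2CC(=O)O[C@H]2C3=NO[C@@H](COCc4ccccc4)[C@@]3(C)[C@@H]1C5(C)OCCO5
A3 | alternative 2 | C6 aldehyde with the C7 enoate and the C8/C9 acetonide | O=C[C@@H](C1(C)OCCO1)[C@](C)(C=C)[C@@H]2OC(C)(C)O[C@@H]2/C=C/C(=O)OC
A4 | alternative 2 | cyclohexanone with C7 acetate arm, C8/C9 acetonide and C5 ketal arm | O=C1[C@H](CC(=O)OC)[C@H]2OC(C)(C)O[C@H]2[C@@](C)(C=C)[C@@H]1C3(C)OCCO3
A5 | alternative 3 | allylic carbonate with the C10 β-keto ester on the trans-lactone | CC(C)(C)[Si](C)(C)O[C@@H](C=C(C)COC(=O)OC)[C@@H]1CC(=O)O[C@H]1C(=O)C(C)C(=O)OC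
A6 | alternative 3 | cyclohexanone with quaternary C10 ester and C5 isopropenyl on the trans-lactone | CC(C)(C)[Si](C)(C)O[C@@H]1[C@@H]2CC(=O)O[C@H]2C(=O)[C@@](C)(C(=O)OC)[C@@H]1C(C)=C
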